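**Retrosynthetic overview**
- Last come oxidation of the oxepanol to the oxepanone (ring D) and, before it, addition of the (E)-alkenyllithium of the right half to the seven-membered lactone of the left half, which closes hemiketal ring B.
- The left lactone comes from Baeyer–Villiger ring expansion of a trans-decalone, made by hydroboration/oxidation of an octalin, made by an enantioselective alkyne-terminated cation–olefin bicyclisation.
- The right half comes from radical vinylation of a trans-diaxial bromohydrin, made from a bicyclic alkene, made by an epoxide-opening cascade of a bis-epoxy alkyne.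
- Both bicyclisations start from one C13 dienyne, built from 5-bromo-2-methylpent-2-ene, acetylide (used twice), oxirane and one methyl group (carboalumination).
- Ring order: left, ring A and a six-membered ring B together, then B expanded to seven atoms; right, ring D then ring C in one step; ring B re-closes as the hemiketal at the coupling.

Assumption: the hemiketal carbon of the target is the thermodynamically preferred anomer and is set by ring–chain equilibration on work-up.
Assumption: the (S)-ligand in step 10 gives the (4aR,8aR) series; if the sense of induction is the opposite, the (R)-ligand is used.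

**Step 1**
Reactants: 1 5-bromo-2-methylpent-2-ene; 2 lithium acetylide–ethane-1,2-diamine complex
Product: 3 6-methylhept-5-en-1-yne
Conditions: DMSO, 10 °C to rt
Reagents that add atoms: none
Why: SN2 alkylation of the acetylide by a primary homoallylic bromide; no stereocentre is formed.

**Step 2**
Reactants: 3 6-methylhept-5-en-1-yne; 4 oxirane
Product: 7 (3E)-4,8-dimethylnona-3,7-dien-1-ol, via alkenylalane 5 (not isolated), via lithium alanate 6 (not isolated)
Conditions: Me3Al (2 equiv), Cp2ZrCl2 (20 mol %), CH2Cl2, rt; then n-BuLi, THF, −78 °C; oxirane, −30 °C to rt; 1 M HCl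
Reagents that add atoms: trimethylaluminium, C[Al](C)C (the methyl group); n-butyllithium, [Li]CCCC (lithium and butyl of 6 only)
Why: Negishi carboalumination adds methyl and aluminium syn across the terminal alkyne, which fixes the E-trisubstituted alkene, and the derived alanate opens oxirane with retention of that geometry.

**Step 3**
Reactants: 7 (3E)-4,8-dimethylnona-3,7-dien-1-ol
Product: 8 (3E)-1-iodo-4,8-dimethylnona-3,7-diene
Conditions: I2, PPh3, imidazole, CH2Cl2, 0 °C
Reagents that add atoms: iodine, II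
Why: Appel-type (Garegg–Samuelsson) substitution of the primary alcohol; the alkenes are untouched.

**Step 4**
Reactants: 8 (3E)-1-iodo-4,8-dimethylnona-3,7-diene; 2 lithium acetylide–ethane-1,2-diamine complex
Product: 9 (5E)-6,10-dimethylundeca-5,9-dien-1-yne
Conditions: DMSO, rt
Reagents that add atoms: none
Why: SN2 alkylation of the acetylide by the primary iodide gives the C13 dienyne that both halves share.

**Step 5**
Reactants: 9 (5E)-6,10-dimethylundeca-5,9-dien-1-yne
Product: 10 (2R,3R)-3-(but-3-yn-1-yl)-2-{2-[(2R)-3,3-dimethyloxiran-2-yl]ethyl}-2-methyloxirane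
Conditions: D-fructose-derived Shi ketone (30 mol %), KHSO5 (as 2KHSO5·KHSO4·K2SO4), K2CO3, Bu4NHSO4, MeCN/dimethoxymethane/aq. Na2B4O7 buffer, 0 °C
Reagents that add atoms: potassium peroxymonosulfate, [K+].[O-]S(=O)(=O)OO (both epoxide oxygens)
Why: Shi asymmetric epoxidation (chiral dioxirane, spiro transition state) converts both trisubstituted alkenes into the (R) and (R,R) epoxides, while the terminal alkyne is inert.

**Step 6**
Reactants: 10 (2R,3R)-3-(but-3-yn-1-yl)-2-{2-[(2R)-3,3-dimethyloxiran-2-yl]ethyl}-2-methyloxirane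
Product: 11 (3R,5aR,9aR)-2,2,5a-trimethyl-3-[(trimethylsilyl)oxy]-2,3,4,5,5a,8,9,9a-octahydro-1-benzoxepin-7-yl trifluoromethanesulfonate
Conditions: TMSOTf (1.2 equiv), 2,6-di-tert-butyl-4-methylpyridine (0.5 equiv), CH2Cl2, −78 °C; Et3N quench
Reagents that add atoms: trimethylsilyl trifluoromethanesulfonate, C[Si](C)(C)OS(=O)(=O)C(F)(F)F
Why: Proposed new method: TMSOTf silylates the terminal epoxide, the internal epoxide oxygen opens it 7-endo at the dimethyl-substituted carbon to give a bicyclic epoxonium ion, the terminal alkyne carbon attacks the tertiary epoxonium carbon from the back (6-endo, inversion at C-5a, hence the trans ring fusion; C-3 and C-9a keep the configurations set by the Shi epoxides) and triflate captures the incipient cyclohexenyl cation, which fixes the double bond at C6=C7; the closest known reactions are Lewis-acid epoxide-opening oxa/carbacyclisation cascades of polyepoxides ended by alkenes, enol silanes or propargylsilanes, and alkyne Prins cyclisations that give cyclic alkenyl triflates.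

**Step 7**
Reactants: 11 (3R,5aR,9aR)-2,2,5a-trimethyl-3-[(trimethylsilyl)oxy]-2,3,4,5,5a,8,9,9a-octahydro-1-benzoxepin-7-yl trifluoromethanesulfonate
Product: 13 (3R,5aR,9aR)-2,2,5a,7-tetramethyl-2,3,4,5,5a,8,9,9a-octahydro-1-benzoxepin-3-ol, via silyl ether 12 (not isolated)
Conditions: MeMgBr (2 equiv), Fe(acac)3 (5 mol %), THF/NMP, −30 to 0 °C; then 1 M HCl, THF, 0 °C
Reagents that add atoms: methylmagnesium bromide, C[Mg]Br
Why: Iron-catalysed Kumada-type coupling replaces the alkenyl triflate by methyl without moving the double bond, and the acid work-up removes the silyl ether; no stereocentre changes.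

**Step 8**
Reactants: 13 (3R,5aR,9aR)-2,2,5a,7-tetramethyl-2,3,4,5,5a,8,9,9a-octahydro-1-benzoxepin-3-ol
Product: 14 (3R,5aS,6S,7S,9aR)-6-bromo-2,2,5a,7-tetramethyldecahydro-1-benzoxepine-3,7-diol
Conditions: NBS (1.1 equiv), acetone/H2O 4:1, 0 °C
Reagents that add atoms: N-bromosuccinimide, O=C1CCC(=O)N1Br; water, O
Why: Bromohydrin formation: the bromonium ion forms on the α face, anti to the axial 5a-methyl group, and water opens it at the tertiary carbon in the trans-diaxial (Fürst–Plattner) sense, which sets 7-OH β and 6-Br α.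

**Step 9**
Reactants: 14 (3R,5aS,6S,7S,9aR)-6-bromo-2,2,5a,7-tetramethyldecahydro-1-benzoxepine-3,7-diol
Product: 15 (3R,5aR,6S,7S,9aR)-2,2,5a,7-tetramethyl-6-[(E)-2-(tributylstannyl)ethenyl]decahydro-1-benzoxepine-3,7-diol
Conditions: (E)-Bu3SnCH=CHSnBu3 (3 equiv), AIBN (0.2 equiv), PhMe, 90 °C
Reagents that add atoms: (E)-1,2-bis(tributylstannyl)ethene, CCCC[Sn](CCCC)(CCCC)/C=C/[Sn](CCCC)(CCCC)CCCC
Why: Radical addition–fragmentation (Keck-type vinyl transfer): the C-6 radical is trapped on its axial α face, anti to the axial 5a-methyl and 7-hydroxyl groups, which sets C-6, and loss of Bu3Sn• gives the E-alkenylstannane.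

**Step 10**
Reactants: 9 (5E)-6,10-dimethylundeca-5,9-dien-1-yne
Product: 16 (4aR,8aR)-2-chloro-5,5,8a-trimethyl-3,4,4a,5,6,7,8,8a-octahydronaphthalene
Conditions: (S)-3,3′-dichloro-1,1′-bi-2-naphthol·SbCl5 (1:1 complex, 1.0 equiv), CH2Cl2, −78 °C; aq. NaHCO3
Reagents that add atoms: antimony pentachloride (as the binaphthol complex), Cl[Sb](Cl)(Cl)(Cl)Cl (the chlorine)
Why: Proposed new method: the chiral Brønsted acid protonates the terminal isopropylidene group on one face, the (E)-alkene relays the cation through a chair–chair transition state (anti addition, hence trans-fused C-4a/C-8a), the terminal alkyne carbon closes ring B 6-endo and chloride from the antimonate captures the cyclohexenyl cation at C-2; the closest known reactions are enantioselective proton-initiated polyene cyclisations with binaphthol·SbCl5 or binaphthol·SnCl4 acids that end on arenes, and racemic cation–olefin cyclisations that end on alkynes with halide capture.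

**Step 11**
Reactants: 16 (4aR,8aR)-2-chloro-5,5,8a-trimethyl-3,4,4a,5,6,7,8,8a-octahydronaphthalene
Product: 17 (4aR,8aS)-2,5,5,8a-tetramethyl-3,4,4a,5,6,7,8,8a-octahydronaphthalene
Conditions: MeMgBr (2 equiv), Ni(dppp)Cl2 (5 mol %), THF, 50 °C
Reagents that add atoms: methylmagnesium bromide, C[Mg]Br
Why: Kumada–Corriu coupling of the alkenyl chloride with retention of the double-bond position; no stereocentre changes (the descriptor at C-8a changes only through priorities).

**Step 12**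
Reactants: 17 (4aR,8aS)-2,5,5,8a-tetramethyl-3,4,4a,5,6,7,8,8a-octahydronaphthalene
Product: 19 (2R,4aR,8aR)-2,5,5,8a-tetramethyloctahydronaphthalen-1(2H)-one, via alkylborane 18 (not isolated)
Conditions: BH3·THF (1.2 equiv), THF, 0 °C to rt; then N-methylmorpholine N-oxide (5 equiv), Pr4N[RuO4] (5 mol %), 4 Å sieves, CH2Cl2, rt
Reagents that add atoms: borane–tetrahydrofuran, B.C1CCOC1 (boron of 18 only); N-methylmorpholine N-oxide, C[N+]1([O-])CCOCC1 (the ketone oxygen)
Why: Hydroboration then one-pot oxidation of the C–B bond and of the carbinol: boron adds to C-1 and hydrogen to C-2 syn from the α face, anti to the angular methyl group, so the 2-methyl group ends up β (cis to the angular methyl), and the neutral oxidation does not enolise the ketone.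

**Step 13**
Reactants: 19 (2R,4aR,8aR)-2,5,5,8a-tetramethyloctahydronaphthalen-1(2H)-one
Product: 20 (3R,5aR,9aR)-3,6,6,9a-tetramethyloctahydro-1-benzoxepin-2(3H)-one
Conditions: mCPBA (2 equiv), Na2HPO4, CH2Cl2, rt
Reagents that add atoms: 3-chloroperbenzoic acid, OOC(=O)c1cccc(Cl)c1
Why: Baeyer–Villiger ring expansion (1,2-shift in the Criegee adduct): the fully substituted C-8a migrates in preference to the secondary C-2, with retention at C-8a and no change at C-2, so the cyclohexanone becomes the seven-membered lactone with oxygen on the methyl-bearing ring-fusion carbon.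

**Step 14**
Reactants: 15 (3R,5aR,6S,7S,9aR)-2,2,5a,7-tetramethyl-6-[(E)-2-(tributylstannyl)ethenyl]decahydro-1-benzoxepine-3,7-diol; 20 (3R,5aR,9aR)-3,6,6,9a-tetramethyloctahydro-1-benzoxepin-2(3H)-one
Product: 22 (2R,3R,5aR,9aR)-2-{(E)-2-[(3R,5aR,6S,7S,9aR)-3,7-dihydroxy-2,2,5a,7-tetramethyldecahydro-1-benzoxepin-6-yl]ethenyl}-3,6,6,9a-tetramethyldecahydro-1-benzoxepin-2-ol, via alkenyllithium 21 (not isolated)
Conditions: n-BuLi (3.2 equiv), THF, −78 °C; then 20 (1.3 equiv), −78 °C; aq. NH4Cl, then rt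
Reagents that add atoms: n-butyllithium, [Li]CCCC (lithium of 21 only)
Why: Tin–lithium exchange with retention of the E geometry, then acyl addition to the lactone; the lithium hemiketalate resists a second addition, C-3 is not enolised at −78 °C, and the hemiketal carbon settles on work-up as the anomer with axial hydroxyl and equatorial alkenyl group.

**Step 15**
Reactants: 22 (the hemiketal triol from step 14)
Product: 23 (5aR,6S,7S,9aR)-7-hydroxy-6-{(E)-2-[(2R,3R,5aR,9aR)-2-hydroxy-3,6,6,9a-tetramethyldecahydro-1-benzoxepin-2-yl]ethenyl}-2,2,5a,7-tetramethyloctahydro-1-benzoxepin-3(2H)-one (the target)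
Conditions: Dess–Martin periodinane (1.5 equiv), NaHCO3, CH2Cl2, 0 °C to rt
Reagents that add atoms: none
Why: Dess–Martin oxidation of the only secondary alcohol; the two tertiary alcohols and the tertiary hemiketal cannot be oxidised, and the buffer protects the allylic hemiketal.

**Compound list**
1 | 5-bromo-2-methylpent-2-ene | CC(C)=CCCBr | starting material
2 | lithium acetylide–ethane-1,2-diamine complex | [Li+].[C-]#C.NCCN | starting material
3 | 6-methylhept-5-en-1-yne | CC(C)=CCCC#C | intermediate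
4 | oxirane | C1CO1 | starting material
5 | [(1E)-2,6-dimethylhepta-1,5-dien-1-yl]dimethylalane | CC(C)=CCC/C(C)=C/[Al](C)C | intermediate
6 | lithium butyl[(1E)-2,6-dimethylhepta-1,5-dien-1-yl]dimethylaluminate | [Li+].CC(C)=CCC/C(C)=C/[Al-](C)(C)CCCC | intermediate
7 | (3E)-4,8-dimethylnona-3,7-dien-1-ol | CC(C)=CCC/C(C)=C/CCO | intermediate
8 | (3E)-1-iodo-4,8-dimethylnona-3,7-diene | CC(C)=CCC/C(C)=C/CCI | intermediate
9 | (5E)-6,10-dimethylundeca-5,9-dien-1-yne | CC(C)=CCC/C(C)=C/CCC#C | intermediate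
10 | (2R,3R)-3-(but-3-yn-1-yl)-2-{2-[(2R)-3,3-dimethyloxiran-2-yl]ethyl}-2-methyloxirane | CC1(C)O[C@@H]1CC[C@@]1(C)O[C@@H]1CCC#C | intermediate
11 | (3R,5aR,9aR)-2,2,5a-trimethyl-3-[(trimethylsilyl)oxy]-2,3,4,5,5a,8,9,9a-octahydro-1-benzoxepin-7-yl trifluoromethanesulfonate | C=1[C@@]2(C)CC[C@@H](O[Si](C)(C)C)C(C)(C)O[C@@H]2CCC=1OS(=O)(=O)C(F)(F)F | intermediate
12 | trimethyl{[(3R,5aR,9aR)-2,2,5a,7-tetramethyl-2,3,4,5,5a,8,9,9a-octahydro-1-benzoxepin-3-yl]oxy}silane | C=1[C@@]2(C)CC[C@@H](O[Si](C)(C)C)C(C)(C)O[C@@H]2CCC=1C | intermediate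
13 | (3R,5aR,9aR)-2,2,5a,7-tetramethyl-2,3,4,5,5a,8,9,9a-octahydro-1-benzoxepin-3-ol | C=1[C@@]2(C)CC[C@@H](O)C(C)(C)O[C@@H]2CCC=1C | intermediate
14 | (3R,5aS,6S,7S,9aR)-6-bromo-2,2,5a,7-tetramethyldecahydro-1-benzoxepine-3,7-diol | Br[C@H]1[C@@]2(C)CC[C@@H](O)C(C)(C)O[C@@H]2CC[C@]1(C)O | intermediate
15 | (3R,5aR,6S,7S,9aR)-2,2,5a,7-tetramethyl-6-[(E)-2-(tributylstannyl)ethenyl]decahydro-1-benzoxepine-3,7-diol | CCCC[Sn](CCCC)(CCCC)/C=C/[C@H]1[C@@]2(C)CC[C@@H](O)C(C)(C)O[C@@H]2CC[C@]1(C)O | intermediate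
16 | (4aR,8aR)-2-chloro-5,5,8a-trimethyl-3,4,4a,5,6,7,8,8a-octahydronaphthalene | ClC=1CC[C@@H]2C(C)(C)CCC[C@@]2(C)C=1 | intermediate
17 | (4aR,8aS)-2,5,5,8a-tetramethyl-3,4,4a,5,6,7,8,8a-octahydronaphthalene | CC=1CC[C@@H]2C(C)(C)CCC[C@@]2(C)C=1 | intermediate
18 | [(1S,2R,4aR,8aS)-2,5,5,8a-tetramethyldecahydronaphthalen-1-yl]borane | C[C@@H]1CC[C@@H]2C(C)(C)CCC[C@@]2(C)[C@H]1B | intermediate
19 | (2R,4aR,8aR)-2,5,5,8a-tetramethyloctahydronaphthalen-1(2H)-one | C[C@@H]1CC[C@@H]2C(C)(C)CCC[C@@]2(C)C1=O | intermediate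
20 | (3R,5aR,9aR)-3,6,6,9a-tetramethyloctahydro-1-benzoxepin-2(3H)-one | C[C@@H]1CC[C@@H]2C(C)(C)CCC[C@@]2(C)OC1=O | intermediate
21 | (E)-2-[(3R,5aR,6S,7S,9aR)-3,7-bis(lithiooxy)-2,2,5a,7-tetramethyldecahydro-1-benzoxepin-6-yl]ethenyllithium | [Li]/C=C/[C@H]1[C@@]2(C)CC[C@@H](O[Li])C(C)(C)O[C@@H]2CC[C@]1(C)O[Li] | intermediate
22 | (2R,3R,5aR,9aR)-2-{(E)-2-[(3R,5aR,6S,7S,9aR)-3,7-dihydroxy-2,2,5a,7-tetramethyldecahydro-1-benzoxepin-6-yl]ethenyl}-3,6,6,9a-tetramethyldecahydro-1-benzoxepin-2-ol | C[C@@H]1CC[C@@H]2C(C)(C)CCC[C@@]2(C)O[C@@]1(O)/C=C/[C@H]1[C@@]2(C)CC[C@@H](O)C(C)(C)O[C@@H]2CC[C@]1(C)O | intermediate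
23 | (5aR,6S,7S,9aR)-7-hydroxy-6-{(E)-2-[(2R,3R,5aR,9aR)-2-hydroxy-3,6,6,9a-tetramethyldecahydro-1-benzoxepin-2-yl]ethenyl}-2,2,5a,7-tetramethyloctahydro-1-benzoxepin-3(2H)-one | C[C@@H]1CC[C@@H]2C(C)(C)CCC[C@@]2(C)O[C@@]1(O)/C=C/[C@H]1[C@@]2(C)CCC(=O)C(C)(C)O[C@@H]2CC[C@]1(C)O | target

**Step count and risks**
Total step count: 15. Longest linear sequence: 11 steps (1–4, 5–9, 14, 15).

Step 6 (new cascade; the alkyne may be too weak a nucleophile for the epoxonium ion). The fallback uses the known propargylsilane termination; it sets out from iodide 8 and comes back to the route at silyl ether 12. Iodide 8 is alkylated with lithiated 1-(trimethylsilyl)propyne to give trimethyl[(6E)-7,11-dimethyldodeca-6,10-dien-1-yn-1-yl]silane F1. K2CO3 in MeOH gives (6E)-7,11-dimethyldodeca-6,10-dien-1-yne F2, and n-BuLi then ICH2SiMe3 give trimethyl[(7E)-8,12-dimethyltrideca-7,11-dien-2-yn-1-yl]silane F3. Shi epoxidation as in step 5 gives (2R,3R)-2-{2-[(2R)-3,3-dimethyloxiran-2-yl]ethyl}-2-methyl-3-[6-(trimethylsilyl)hex-4-yn-1-yl]oxirane F4. TMSOTf with the hindered pyridine then runs the same oxepane-then-carbocycle cascade, ended by SE2′ attack of the propargylsilane, to give the allene (3R,5aR,9aR)-6-ethenylidene-2,2,5a-trimethyl-3-[(trimethylsilyl)oxy]decahydro-1-benzoxepine F5. Ozonolysis (O3, then Me2S) gives (3R,5aS,9aR)-2,2,5a-trimethyl-3-[(trimethylsilyl)oxy]octahydro-1-benzoxepin-6(2H)-one F6, and LDA/MeI methylates its only enolisable position to give (3R,5aS,9aR)-2,2,5a,7-tetramethyl-3-[(trimethylsilyl)oxy]octahydro-1-benzoxepin-6(2H)-one F7 (either C-7 epimer). KHMDS/PhNTf2 gives (3R,5aS,9aR)-2,2,5a,7-tetramethyl-3-[(trimethylsilyl)oxy]-2,3,4,5,5a,8,9,9a-octahydro-1-benzoxepin-6-yl trifluoromethanesulfonate F8, which Pd(OAc)2/PPh3, Bu3N and HCO2H reduce to 12.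

Step 10 (new enantioselective bicyclisation; the ee or the chloride capture may fall short). The fallback replaces asymmetric induction by resolution; it sets out from dienyne 9 and comes back at alkene 17. The achiral acid SnCl4·2-methoxyphenol cyclises 9 (alkyne-terminated cation–olefin cyclisation with chloride capture, established in the racemic series) to racemic (4aR*,8aR*)-2-chloro-5,5,8a-trimethyl-3,4,4a,5,6,7,8,8a-octahydronaphthalene F9. Methylation as in step 11 gives racemic (4aR*,8aS*)-2,5,5,8a-tetramethyl-3,4,4a,5,6,7,8,8a-octahydronaphthalene F10. A Shi epoxidation run as a kinetic resolution, with the ketone enantiomer matched to the unwanted alkene, converts that enantiomer into (1S,2R,4aS,8aS)-1,2-epoxy-2,5,5,8a-tetramethyldecahydronaphthalene F11 and leaves 17.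

Step 14 (over-addition to the lactone or poor addition of the hindered trianion). The fallback joins the halves by a neutral radical vinyl transfer; it sets out from lactone 20 and comes back at 22, and step 9 is then not needed. Lactone 20 and acetylide 2 give (2R,3R,5aR,9aR)-2-ethynyl-3,6,6,9a-tetramethyldecahydro-1-benzoxepin-2-ol F12. Radical hydrostannation (Bu3SnH, AIBN) gives (2R,3R,5aR,9aR)-3,6,6,9a-tetramethyl-2-[(E)-2-(tributylstannyl)ethenyl]decahydro-1-benzoxepin-2-ol F13, which is in equilibrium with its open β-stannyl enone. Heating F13 with bromohydrin 14 and AIBN (addition of the C-6 radical to the tin-bearing carbon of the enone, then loss of Bu3Sn•) gives 22.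

**Further compounds**
F1 | step 6 | trimethyl[(6E)-7,11-dimethyldodeca-6,10-dien-1-yn-1-yl]silane | CC(C)=CCC/C(C)=C/CCCC#C[Si](C)(C)C
F2 | step 6 | (6E)-7,11-dimethyldodeca-6,10-dien-1-yne | CC(C)=CCC/C(C)=C/CCCC#C
F3 | step 6 | trimethyl[(7E)-8,12-dimethyltrideca-7,11-dien-2-yn-1-yl]silane | CC(C)=CCC/C(C)=C/CCCC#CC[Si](C)(C)C
F4 | step 6 | (2R,3R)-2-{2-[(2R)-3,3-dimethyloxiran-2-yl]ethyl}-2-methyl-3-[6-(trimethylsilyl)hex-4-yn-1-yl]oxirane | CC1(C)O[C@@H]1CC[C@@]1(C)O[C@@H]1CCCC#CC[Si](C)(C)C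
F5 | step 6 | (3R,5aR,9aR)-6-ethenylidene-2,2,5a-trimethyl-3-[(trimethylsilyl)oxy]decahydro-1-benzoxepine | C=C=C1[C@@]2(C)CC[C@@H](O[Si](C)(C)C)C(C)(C)O[C@@H]2CCC1
F6 | step 6 | (3R,5aS,9aR)-2,2,5a-trimethyl-3-[(trimethylsilyl)oxy]octahydro-1-benzoxepin-6(2H)-one | O=C1[C@@]2(C)CC[C@@H](O[Si](C)(C)C)C(C)(C)O[C@@H]2CCC1
F7 | step 6 | (3R,5aS,9aR)-2,2,5a,7-tetramethyl-3-[(trimethylsilyl)oxy]octahydro-1-benzoxepin-6(2H)-one | O=C1[C@@]2(C)CC[C@@H](O[Si](C)(C)C)C(C)(C)O[C@@H]2CCC1C
F8 | step 6 | (3R,5aS,9aR)-2,2,5a,7-tetramethyl-3-[(trimethylsilyl)oxy]-2,3,4,5,5a,8,9,9a-octahydro-1-benzoxepin-6-yl trifluoromethanesulfonate | FC(F)(F)S(=O)(=O)OC=1[C@@]2(C)CC[C@@H](O[Si](C)(C)C)C(C)(C)O[C@@H]2CCC=1C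
F9 | step 10 | racemic (4aR*,8aR*)-2-chloro-5,5,8a-trimethyl-3,4,4a,5,6,7,8,8a-octahydronaphthalene | ClC=1CC[C@@H]2C(C)(C)CCC[C@@]2(C)C=1.ClC=1CC[C@H]2C(C)(C)CCC[C@]2(C)C=1
F10 | step 10 | racemic (4aR*,8aS*)-2,5,5,8a-tetramethyl-3,4,4a,5,6,7,8,8a-octahydronaphthalene | CC=1CC[C@@H]2C(C)(C)CCC[C@@]2(C)C=1.CC=1CC[C@H]2C(C)(C)CCC[C@]2(C)C=1
F11 | step 10 | (1S,2R,4aS,8aS)-1,2-epoxy-2,5,5,8a-tetramethyldecahydronaphthalene | C[C@@]1(O2)CC[C@H]3C(C)(C)CCC[C@]3(C)[C@@H]12
F12 | step 14 | (2R,3R,5aR,9aR)-2-ethynyl-3,6,6,9a-tetramethyldecahydro-1-benzoxepin-2-ol | C[C@@H]1CC[C@@H]2C(C)(C)CCC[C@@]2(C)O[C@@]1(O)C#C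
F13 | step 14 | (2R,3R,5aR,9aR)-3,6,6,9a-tetramethyl-2-[(E)-2-(tributylstannyl)ethenyl]decahydro-1-benzoxepin-2-ol | C[C@@H]1CC[C@@H]2C(C)(C)CCC[C@@]2(C)O[C@@]1(O)/C=C/[Sn](CCCC)(CCCC)CCCC
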